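All runs stem from a simulated flask on assumed constants; noise was put on by code.

Stop this flask early, and reckon its height from the reagent, not from the catalyst.

common to all: starting material 1.1 M
- oak: reagent 2.2 M; catalyst 37 mM; run made earlier
- cedar: reagent 2.2 M; catalyst 82 mM; run made earlier
- flask: reagent 2.20 M; catalyst 55 mM; time 50 min

| run | time / min | target / % |
|---|---|---|
| oak | 0.333 | 20 |
| oak | 1.33 | 26 |
| oak | 6.00 | 15 |
| oak | 30.0 | 5 |
| cedar | 0.333 | 26 |
| cedar | 1.33 | 25 |
| cedar | 6.00 | 17 |
| cedar | 30.0 | 3 |

(readings scatter by 1.5 percentage points)
1. time, not beyond 50 min, at which the flask holds most target
2. the amount of target, in percent of the starting material charged, at that time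
- a species is counted by the starting material in it: one side product counts as two
- what may be going on: starting material + reagent + catalyst <-> target + catalyst; starting material + target -> side product; target <-> isomer of the product

Making is the fast rung. Take oak's first reading as a pseudo-first-order rise and scale it by catalyst: this flask then gets a rise half-time of 0.696 min, and I put the peak there. The fall is the slow rung: oak's last two readings give a half-life of about 15.1 min, much longer than the rise.

For the height, oak's and cedar's highest readings are 26 % and 26 %, although cedar holds 2.22 times the catalyst. A catalyst speeds both directions of the first step and leaves that step's equilibrium where it is, so I watch the reagent. Let g, the peak odds per molar reagent, be target over the rest of the charge at oak's peak reading, divided by the reagent charge: 0.160 L mol⁻¹. The reagent charge is the same here, so g simply carries oak's reading over, and I expect about 26.0 % in this flask.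

The forecast gave 0.9 min and 27 %, its time on the ground that “Formation scales with catalyst”; my time is shorter.

The flask peaks at 0.718 min with 27.1 %, earlier than the forecast.

    starting material + reagent + catalyst ⇌ target + catalyst, rate k1*[starting material]*[reagent]*[catalyst] forward; the back reaction follows from the equilibrium constant (K = 0.260 L mol⁻¹, k = 0.210 L² mol⁻² s⁻¹)
    starting material + target → side product (k = 0.00660 L mol⁻¹ s⁻¹)
    target ⇌ isomer of the product (K = 9.00, k = 5.60 × 10⁻⁴ s⁻¹)

The height is where g earns its place: without the falling back of target to starting material and reagent, the highest target rises from 27.1 % to 66.6 %, the largest single effect on it. In the neighbour flask, with 0.88 M of reagent, g gives 12.3 %; the computed best there is 12.8 %.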